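## Analysis of the target

The target 14 is a 3,3'-linked dimer of a 7,4'-dihydroxyflavanone. Two chroman-4-one units (ring A fused to the pyranone ring C, ring B as the 4-hydroxyphenyl group on C2) are joined by one bond between C3 and C3'. It has four contiguous stereocentres, C2, C3, C3' and C2', with the configuration (2S,3R,3'S,2'R). The two halves are mirror images, so the compound is meso, and in each pyranone ring the aryl group at C2 and the chromanone at C3 are trans (H-2 and H-3 anti).

The sensitive groups are these: the benzylic aryl ether bond O1–C2, which opens by retro-oxa-Michael reaction under base and, with a 4-hydroxyphenyl group on C2, by ionisation under acid; the enolisable C3–H next to each ketone; and four free phenols. The 2,3-trans arrangement within a ring is the favoured one and can be corrected by equilibration. The relationship across C3–C3' (meso, not C2-symmetric) has no such bias, and the central bond joins two hindered tertiary carbons. Fixing that relationship and carrying it through is the main difficulty.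

The strategy rests on one feature: C4 and C4' are aryl ketone carbons bonded to C4a and C4a' of rings A, and C4a lies ortho to O1 and para to the oxygen at C7. That is the position where a 3-alkoxyphenyl ether is acylated most readily. If both C4–C4a bonds are cut, C4 and C4' become the carboxyl carbons of a 2,3-disubstituted succinic acid, C3 and C3' its methine carbons, and rings A become plain aryl ethers on C2 and C2'.

## Retrosynthetic reasoning

**14 to 13.** The O–CH3 bonds of ring A are cut last. Ring A must be an alkoxyarene, not a phenol, when it is acylated, and a methyl ether survives a strongly acidic dehydrating medium. The forward step is a Lewis-acid demethylation of 13 that must leave O1–C2 closed.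

**13 to 12 to 11.** The ring B oxygens are traced back to C–B bonds in 12 and then to C–Br bonds in 11. The para substituent of ring B decides whether the benzylic C2–O1 bond survives acid. Bromine is inert, mildly deactivating and can be exchanged late. The forward steps are a Miyaura borylation and an ipso-oxidation under non-basic conditions.

**11 to 9 (key disconnection).** The C4–C4a and C4'–C4a' bonds are cut, which gives the meso diacid 9 by way of the half-cyclised keto acid 10. Both pyranone rings then come from an acyclic, symmetrical precursor that already holds all four stereocentres. The forward reaction must acylate each ring A at C-6, leave the bromophenyl rings alone and keep the benzylic ethers.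

**9 to 8.** The carboxyl groups are carried as tert-butyl esters. They are removed by acid, so the β-aryloxy acid never meets base, which would expel the phenoxide. They also lactonise less readily with a γ-hydroxyl group in earlier intermediates.

**8 to 6 and 7.** The two benzylic C–O bonds are cut, and the oxygen stays with 3-methoxyphenol 7. The forward step is a substitution with inversion at both carbinol carbons. The anti,anti array of 8 therefore requires the syn,syn diol 6.

**6 to 5.** The carbinol C–H bonds are cut, which leads to diketone 5. A twofold aldol addition of a succinate bis-enolate to an aromatic aldehyde would have to control all four centres at once and has no handle on the central relationship. In 5 the problem is reduced to one relationship, and a chelation-controlled reduction then sets each carbinol syn to its neighbour.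

**5 to 3.** The central C–C bond is cut into two molecules of β-keto ester 3, joined in the forward direction through the α-iodo ester 4. The two stereocentres of 5 are α-carbons of β-keto esters and interconvert, so the meso form can be collected by crystallisation.

**3 to 1 and 2.** The bond between the ketone carbon and the α-carbon is cut, a crossed Claisen condensation of 1 with the non-enolisable ester 2.

## Alternatives that were turned down

**Alternative 1:** The disconnection is at C3–C4 and C3'–C4'. The two ketone carbons are read as the carbons of bis[4-methoxy-2-(methoxymethoxy)phenyl]acetylene A1, and C3, C3', C2 and C2' as the four carbons of maleic anhydride A2. The forward key step is a sensitised [2+2] photocycloaddition of A1 to A2 giving the cis-fused cyclobutene anhydride A3, whose double bond is a masked 1,4-diketone.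

- For it: the cis ring fusion of A3 fixes the C3/C3' relationship as meso by construction. This is a firmer basis than the crystallisation used at 5, and on this point the alternative is stronger. Both rings A also arrive in one symmetrical component.
- Against it: after oxidative cleavage of the double bond, C3 and C3' sit between a ketone and an anhydride carbonyl and epimerise as easily as in 5, so the advantage is not kept. Each anhydride carbonyl must then become a carbon bearing hydrogen, ring B and O1. That needs aryl addition in the presence of two aryl ketones, reduction, removal of the acetal groups and closure at O1–C2, with C2 and C2' formed last under no control but equilibration. The electron-rich diarylcyclobutene is also open to electrocyclic ring opening and stilbene-type photocyclisation.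
- Comparison: it is clearly longer after its key step. The chosen strategy gives up the built-in meso relation but has every skeletal atom and all four stereocentres in place before the ring-forming step, with three functional-group steps after it.

**Alternative 2:** The disconnection is at C2–C3 and C2'–C3'. (1E,3E)-1,4-Bis(4-methoxyphenyl)buta-1,3-diene A4 carries the two rings B, and A2 supplies C3, C3', C4 and C4'. The forward key step is the thermal endo Diels–Alder reaction to the all-cis cyclohexene anhydride A5.

- For it, and here it is stronger than the chosen route: one suprafacial step sets all four stereocentres predictably. The cis anhydride gives the meso relation, and aryl cis to the anhydride carbon becomes 2,3-trans once the ring carbon next to the aryl-bearing carbon is replaced by O1.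
- Against it: the cyclohexene ring is scaffolding. Each aryl-bearing carbon must exchange a carbon substituent for oxygen. This means cleavage to a dialdehyde whose stereocentres are benzylic and α to a formyl group, then a carbon-to-oxygen migration that competes with plain oxidation to the acid. The resulting 4-methoxybenzylic alcohols ionise easily. The anhydride must then acylate two resorcinol-type rings intermolecularly, and the O1–C8a bonds must be closed afterwards, which needs an extra leaving group on each ring A.
- Comparison: the chosen strategy sets the stereocentres in three events instead of one, but forms the C2–O bonds directly and keeps the ring closure for a reaction that the substitution pattern of ring A favours.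

**Alternative 3:** The disconnection is at the two C2–aryl bonds. The precursor is the flat 7,7'-dimethoxy-3,3'-bichromone A6 and the nucleophile is 4-methoxyphenylmagnesium bromide A7. The forward key step is a twofold copper-catalysed conjugate addition with silyl trapping; protonation of the bis(silyl enol ether) would give the tetra-O-methyl ether A8 of 14.

- For it: it is by far the shortest plan. A6 can be assembled by one homocoupling and only demethylation follows A8. On step economy it clearly beats the chosen route.
- Against it: each C2 of A6 is the β-carbon of an α-substituted enone shielded by the other chromone. The 1,4-addition is therefore slow and competes with 1,2-addition and with opening of the enolate by loss of phenoxide. Protonation to the trans isomer is plausible in each ring. Whether the second aryl group enters on the face leading to the meso or the racemic trans,trans isomer is decided across a freely rotating C3–C3' axis by a stereocentre three bonds away. Nothing in the substrate controls the one relationship that equilibration cannot correct. The final fourfold demethylation also frees 4'-phenols that promote opening at O1–C2.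
- Comparison: the chosen strategy is longer but fixes the C3/C3' relationship at the start, in 5, and passes it on by stereospecific steps.

Key step: step 6

Assumption: the meso diastereomer of diketone 5 is taken to be the less soluble one; its assignment against the racemic form must be secured by X-ray diffraction (or by chiral-phase chromatography of diol 6) before material is carried on.

Remark: in the twofold steps on the symmetrical intermediates the half-converted species reacts on under the same reagent and is not numbered, except keto acid 10 of the key step.

## Route

Step 1
Reactants: 1 tert-butyl acetate; 2 methyl 4-bromobenzoate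
Product: 3 tert-butyl 3-(4-bromophenyl)-3-oxopropanoate
Conditions: LiN(SiMe3)2 (2.2 equiv), THF, −78 °C; then 2, −78 → 0 °C; aq NH4Cl
Reagents that add atoms: none
Why: Crossed Claisen condensation: the lithium enolate of 1 adds to the non-enolisable ester 2 and methoxide leaves. The second equivalent of base deprotonates 3 and drives the equilibrium, and the amide base does not touch the aryl bromide.

Step 2
Reactants: 3 tert-butyl 3-(4-bromophenyl)-3-oxopropanoate (two molecules)
Product: 5 di-tert-butyl meso-(2R,3S)-2,3-bis(4-bromobenzoyl)butanedioate, via α-iodo keto ester 4 (not isolated)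
Conditions: NaH, THF, 0 °C; I2 (0.5 equiv), 0 → 25 °C; crystallisation from EtOH with cat. Et3N
Reagents that add atoms: none
Why: Oxidative enolate dimerisation: the sodium enolate of 3 is iodinated to 4, which alkylates a second enolate and forms the central C–C bond. Both new stereocentres are α-carbons of β-keto esters and epimerise through the enol, so the diastereomers interconvert under amine catalysis and the less soluble meso form should be collected by crystallisation.

Step 3
Reactants: 5 di-tert-butyl meso-(2R,3S)-2,3-bis(4-bromobenzoyl)butanedioate
Product: 6 di-tert-butyl (2R,3S)-2-[(R)-(4-bromophenyl)(hydroxy)methyl]-3-[(S)-(4-bromophenyl)(hydroxy)methyl]butanedioate (meso; both β-hydroxy ester units syn)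
Conditions: Zn(BH4)2, Et2O, −20 → 0 °C; aq NH4Cl
Reagents that add atoms: none
Why: Chelation-controlled ketone reduction: Zn2+ bridges each ketone and its β-ester carbonyl, and hydride adds to the chelate face opposite the α-substituent. This gives the syn β-hydroxy ester at both ends (R carbinol next to C2 R, S carbinol next to C3 S). The reagent is not basic, so the α-centres should not epimerise, and esters and aryl bromides are untouched.

Step 4
Reactants: 6 the syn,syn meso diol; 7 3-methoxyphenol (two molecules)
Product: 8 di-tert-butyl (2R,3S)-2-[(S)-(4-bromophenyl)(3-methoxyphenoxy)methyl]-3-[(R)-(4-bromophenyl)(3-methoxyphenoxy)methyl]butanedioate (meso; both units anti)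
Conditions: PPh3, DIAD, toluene, 0 → 25 °C (7 in excess)
Reagents that add atoms: none
Why: Twofold Mitsunobu etherification: 7 protonates the PPh3–DIAD betaine, each benzylic alcohol becomes an oxyphosphonium ion and is displaced by the phenoxide with inversion, turning the syn,syn diol into the anti,anti bis(ether). The 4-bromophenyl group and the β-ester disfavour ionisation, so the displacement should stay SN2.

Step 5
Reactants: 8 the anti,anti bis(aryl ether) di-tert-butyl ester
Product: 9 (2R,3S)-2-[(S)-(4-bromophenyl)(3-methoxyphenoxy)methyl]-3-[(R)-(4-bromophenyl)(3-methoxyphenoxy)methyl]butanedioic acid (meso)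
Conditions: CF3CO2H, Et3SiH, CH2Cl2, 0 → 25 °C
Reagents that add atoms: none
Why: Acidolysis of the tert-butyl esters by alkyl–oxygen cleavage; Et3SiH reduces the tert-butyl cation before it can alkylate the electron-rich aryl ethers. No base meets the β-aryloxy acid, and the 4-bromobenzylic ethers do not ionise in this medium.

Step 6
Reactants: 9 the meso bis(3-aryloxy) succinic acid
Product: 11 meso-(2S,2'R,3R,3'S)-2,2'-bis(4-bromophenyl)-7,7'-dimethoxy-[3,3'-bichromane]-4,4'-dione, via half-cyclised keto acid 10 (not isolated)
Conditions: P2O5/MeSO3H (1:10 w/w), 25 → 40 °C; ice
Reagents that add atoms: none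
Why: In P2O5/MeSO3H each carboxyl group becomes a mixed anhydride and then an acylium ion; a cyclic anhydride between the neighbouring carboxyl groups, if it forms, is itself an acyl donor here and feeds the same path. The acylium carbon attacks C-6 of the 3-methoxyphenyl ether on its own arm, ortho to the ether oxygen and para to methoxy, and loss of a proton gives racemic keto acid 10; the second carboxyl group repeats this and restores the mirror symmetry in 11. The closest known reaction type is the cyclodehydration of 3-aryloxypropanoic acids to chroman-4-ones (intramolecular Friedel–Crafts acylation), with the closure of a 3-(3-methoxyphenoxy)propanoic acid to a 7-methoxychroman-4-one as the direct model. Each pyranone ring closes as a six-membered ring (C4, C3, C2, O1, C8a, C4a) by attack of the arene on the acylium carbon, exo to the C≡O bond; the competing closures are a five-membered indanone onto the 4-bromophenyl ring of the same arm, a six-membered tetralone onto that of the other arm and a seven-membered ring onto the distal aryl ether, the first two onto deactivated rings. No stereocentre is formed: C2, C3, C3' and C2' are those of 9, and its anti,anti arrangement maps onto the 2,3-trans chromanones, which are also the more stable epimers, so enolisation at C3 has no driving force to change them. The step needs site selectivity on ring A (C-6, not C-2 between the two oxygens), given by hindrance at C-2 and para activation by methoxy, and it needs the benzylic C–O bonds to survive, which the 4-bromophenyl groups and the adjacent acyl carbons secure by destabilising a benzylic cation.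

Step 7
Reactants: 11 the dibromo bichromanone
Product: 12 meso-(2S,2'R,3R,3'S)-7,7'-dimethoxy-2,2'-bis[4-(4,4,5,5-tetramethyl-1,3,2-dioxaborolan-2-yl)phenyl]-[3,3'-bichromane]-4,4'-dione
Conditions: B2pin2, PdCl2(dppf)·CH2Cl2 (cat.), KOAc, 1,4-dioxane, 85 °C
Reagents that add atoms: bis(pinacolato)diboron, CC1(C)OB(OC1(C)C)B1OC(C)(C)C(C)(C)O1
Why: Miyaura borylation: zerovalent palladium inserts into each C–Br bond, acetate-assisted transmetalation with the diboron reagent follows, and reductive elimination gives the aryl boronate. KOAc is too weak a base to enolise the chromanones at a useful rate in dioxane, and the methyl ethers keep ring A free of acidic phenols.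

Step 8
Reactants: 12 the bis(pinacol boronate)
Product: 13 meso-(2S,2'R,3R,3'S)-2,2'-bis(4-hydroxyphenyl)-7,7'-dimethoxy-[3,3'-bichromane]-4,4'-dione
Conditions: KHSO5 (as 2KHSO5·KHSO4·K2SO4), acetone/H2O, 0 °C; aq NaHSO3
Reagents that add atoms: potassium peroxymonosulfate, [K+].[O-]S(=O)(=O)OO
Why: ipso-Oxidation of the aryl boronates: peroxymonosulfate adds to boron, the aryl group migrates from boron to oxygen, and the borate ester hydrolyses to the phenol. The medium is weakly acidic, so the flavanone should not ring-open, and the Dakin-type and Algar–Flynn–Oyamada pathways of alkaline peroxide are avoided.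

Step 9
Reactants: 13 the 7,7'-di-O-methyl ether of the target
Product: 14 meso-(2S,2'R,3R,3'S)-7,7'-dihydroxy-2,2'-bis(4-hydroxyphenyl)-[3,3'-bichromane]-4,4'-dione (target, CNP0231820.1)
Conditions: BBr3 (excess), CH2Cl2, −78 → 0 °C; MeOH, then H2O
Reagents that add atoms: none
Why: Lewis-acid demethylation: BBr3 coordinates each methoxy oxygen, bromide attacks the methyl group (SN2), and hydrolysis frees the 7- and 7'-phenols. The methyl group is far more accessible to bromide than the hindered secondary C2, and since trans is the more stable arrangement in each ring, a reversible opening at O1–C2 would return to it.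

## Compound list

1 | tert-butyl acetate | CC(=O)OC(C)(C)C | starting material
2 | methyl 4-bromobenzoate | COC(=O)c1ccc(Br)cc1 | starting material
3 | tert-butyl 3-(4-bromophenyl)-3-oxopropanoate | CC(C)(C)OC(=O)CC(=O)c1ccc(Br)cc1 | intermediate
4 | tert-butyl 3-(4-bromophenyl)-2-iodo-3-oxopropanoate (racemic, not isolated) | CC(C)(C)OC(=O)C(I)C(=O)c1ccc(Br)cc1 | intermediate
5 | di-tert-butyl meso-(2R,3S)-2,3-bis(4-bromobenzoyl)butanedioate | O=C(c1ccc(Br)cc1)[C@H](C(=O)OC(C)(C)C)[C@H](C(=O)OC(C)(C)C)C(=O)c1ccc(Br)cc1 | intermediate
6 | di-tert-butyl (2R,3S)-2-[(R)-(4-bromophenyl)(hydroxy)methyl]-3-[(S)-(4-bromophenyl)(hydroxy)methyl]butanedioate (meso, syn,syn) | O[C@@H](c1ccc(Br)cc1)[C@H](C(=O)OC(C)(C)C)[C@H](C(=O)OC(C)(C)C)[C@H](O)c1ccc(Br)cc1 | intermediate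
7 | 3-methoxyphenol | COc1cccc(O)c1 | starting material
8 | di-tert-butyl (2R,3S)-2-[(S)-(4-bromophenyl)(3-methoxyphenoxy)methyl]-3-[(R)-(4-bromophenyl)(3-methoxyphenoxy)methyl]butanedioate (meso, anti,anti) | COc1cccc(O[C@H](c2ccc(Br)cc2)[C@H](C(=O)OC(C)(C)C)[C@H](C(=O)OC(C)(C)C)[C@@H](Oc2cccc(OC)c2)c2ccc(Br)cc2)c1 | intermediate
9 | (2R,3S)-2-[(S)-(4-bromophenyl)(3-methoxyphenoxy)methyl]-3-[(R)-(4-bromophenyl)(3-methoxyphenoxy)methyl]butanedioic acid (meso; key-step precursor) | COc1cccc(O[C@H](c2ccc(Br)cc2)[C@H](C(=O)O)[C@H](C(=O)O)[C@@H](Oc2cccc(OC)c2)c2ccc(Br)cc2)c1 | intermediate
10 | (2S,3R)-3-(4-bromophenyl)-2-[(2S,3R)-2-(4-bromophenyl)-7-methoxy-4-oxochroman-3-yl]-3-(3-methoxyphenoxy)propanoic acid (racemic, one enantiomer drawn; not isolated) | O=C1c2ccc(OC)cc2O[C@H](c2ccc(Br)cc2)[C@H]1[C@H](C(=O)O)[C@@H](Oc1cccc(OC)c1)c1ccc(Br)cc1 | intermediate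
11 | meso-(2S,2'R,3R,3'S)-2,2'-bis(4-bromophenyl)-7,7'-dimethoxy-[3,3'-bichromane]-4,4'-dione (key-step product) | O=C1c2ccc(OC)cc2O[C@H](c2ccc(Br)cc2)[C@H]1[C@@H]1C(=O)c2ccc(OC)cc2O[C@H]1c1ccc(Br)cc1 | intermediate
12 | meso-(2S,2'R,3R,3'S)-7,7'-dimethoxy-2,2'-bis[4-(4,4,5,5-tetramethyl-1,3,2-dioxaborolan-2-yl)phenyl]-[3,3'-bichromane]-4,4'-dione | O=C1c2ccc(OC)cc2O[C@H](c2ccc(B3OC(C)(C)C(C)(C)O3)cc2)[C@H]1[C@@H]1C(=O)c2ccc(OC)cc2O[C@H]1c1ccc(B2OC(C)(C)C(C)(C)O2)cc1 | intermediate
13 | meso-(2S,2'R,3R,3'S)-2,2'-bis(4-hydroxyphenyl)-7,7'-dimethoxy-[3,3'-bichromane]-4,4'-dione | O=C1c2ccc(OC)cc2O[C@H](c2ccc(O)cc2)[C@H]1[C@@H]1C(=O)c2ccc(OC)cc2O[C@H]1c1ccc(O)cc1 | intermediate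
14 | meso-(2S,2'R,3R,3'S)-7,7'-dihydroxy-2,2'-bis(4-hydroxyphenyl)-[3,3'-bichromane]-4,4'-dione | O=C1c2ccc(O)cc2O[C@H](c2ccc(O)cc2)[C@H]1[C@@H]1C(=O)c2ccc(O)cc2O[C@H]1c1ccc(O)cc1 | target

## Step count and least certain steps

Total: 9 steps. Longest linear sequence: 9 steps (1 and 2 to 14); 7 enters at step 4.

**Step 6 (key step).** The most likely failure is loss of the aryl ether before or after acylation. The acylium ion or mixed anhydride can lose the α-proton and expel 3-methoxyphenol (acid-promoted retro-oxa-Michael), giving arylidene succinic derivatives. The benzylic ether can also ionise and re-alkylate ring A on carbon. A lesser risk is closure of the cyclic anhydride between the two carboxyl groups, which would slow the second acylation and expose C3 to epimerisation, or acylation at C-2 of ring A.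

The fallback reverses the polarity of the ring closure. It sets out from 6. Mitsunobu etherification with 2-iodo-5-methoxyphenol under the conditions of step 4 gives the bis(2-iodoaryl) ether di-tert-butyl ester F1, and acidolysis as in step 5 gives the diacid F2. Treatment of F2 with n-BuLi (4 equiv) in THF at −100 °C deprotonates both acids and exchanges iodine for lithium, which is faster than bromine–lithium exchange on the 4-bromophenyl rings. Each aryllithium then adds to its own lithium carboxylate (Parham cyclisation), and acidic work-up releases the two ketones. The sequence comes back to the route at 11.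

**Step 4.** Three processes may compete with the twofold substitution. The activated alcohol can undergo β-elimination to an arylidene succinate, since the α-hydrogen is acidified by the ester. The 1,4-diol can cyclodehydrate to a tetrahydrofuran once one hydroxyl is activated. The distal tert-butyl ester can participate and give a γ-lactone. The hindered secondary carbon slows the wanted SN2. Excess 7 in a non-polar solvent is meant to outrun these, and the tetrahydrofuran closure would have to pass through a ring with three contiguous cis substituents.

The fallback forms the aryl–oxygen bond instead of the alkyl–oxygen bond, so no hydroxyl is turned into a leaving group. It sets out from 5. Reduction under non-chelating conditions (LiEt3BH, CeCl3, THF, −78 °C) should give the anti,anti meso diol F3. Copper-catalysed oxidative O-arylation with potassium (3-methoxyphenyl)trifluoroborate (Cu(OAc)2·H2O, DMAP, 4 Å MS, O2, CH2Cl2, 25 °C) then arylates both hydroxyl groups with retention and comes back to the route at 8.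

**Step 2.** The selection of the meso diastereomer may fail: the racemic form or a mixture may crystallise, or the labile α-centres may epimerise before the reduction.

The fallback moves the selection to the configurationally stable diol stage. It sets out from 3: the uncrystallised dimerisation mixture is reduced under the conditions of step 3. The meso diol 6 is separated by chromatography from the racemic syn,syn diol F4. F4 is re-oxidised with Dess–Martin periodinane to the racemic diketone F5, which equilibrates with 5 under catalytic Et3N and is returned to the reduction. The sequence comes back to the route at 6.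

**Step 9.** The free 4'-phenols and the boron-complexed ketones may promote ring opening at O1–C2 during demethylation, followed by enolisation at C3 and loss of the meso relationship. The 7-methoxy groups, conjugated with the ketone, may also be cleaved slowly.

The fallback changes the order of events so that demethylation is done while ring B still carries bromine. It sets out from 11. BBr3 in CH2Cl2 gives the dibromo bis(phenol) F6. Miyaura borylation as in step 7 gives the bis(boronate) F7, and oxidation with KHSO5 as in step 8 gives the target; the sequence comes back to the route at 14.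

## Further compounds

F1 | step 6 | di-tert-butyl (2R,3S)-2-[(S)-(4-bromophenyl)(2-iodo-5-methoxyphenoxy)methyl]-3-[(R)-(4-bromophenyl)(2-iodo-5-methoxyphenoxy)methyl]butanedioate (meso) | COc1ccc(I)c(O[C@H](c2ccc(Br)cc2)[C@H](C(=O)OC(C)(C)C)[C@H](C(=O)OC(C)(C)C)[C@@H](Oc2cc(OC)ccc2I)c2ccc(Br)cc2)c1
F2 | step 6 | (2R,3S)-2-[(S)-(4-bromophenyl)(2-iodo-5-methoxyphenoxy)methyl]-3-[(R)-(4-bromophenyl)(2-iodo-5-methoxyphenoxy)methyl]butanedioic acid (meso) | COc1ccc(I)c(O[C@H](c2ccc(Br)cc2)[C@H](C(=O)O)[C@H](C(=O)O)[C@@H](Oc2cc(OC)ccc2I)c2ccc(Br)cc2)c1
F3 | step 4 | di-tert-butyl (2R,3S)-2-[(S)-(4-bromophenyl)(hydroxy)methyl]-3-[(R)-(4-bromophenyl)(hydroxy)methyl]butanedioate (meso, anti,anti) | O[C@H](c1ccc(Br)cc1)[C@H](C(=O)OC(C)(C)C)[C@H](C(=O)OC(C)(C)C)[C@@H](O)c1ccc(Br)cc1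
F4 | step 2 | di-tert-butyl (2R,3R)-2,3-bis[(R)-(4-bromophenyl)(hydroxy)methyl]butanedioate (racemic, syn,syn; one enantiomer drawn) | O[C@@H](c1ccc(Br)cc1)[C@H](C(=O)OC(C)(C)C)[C@@H](C(=O)OC(C)(C)C)[C@@H](O)c1ccc(Br)cc1
F5 | step 2 | di-tert-butyl (2R,3R)-2,3-bis(4-bromobenzoyl)butanedioate (racemic; one enantiomer drawn) | O=C(c1ccc(Br)cc1)[C@H](C(=O)OC(C)(C)C)[C@@H](C(=O)OC(C)(C)C)C(=O)c1ccc(Br)cc1
F6 | step 9 | meso-(2S,2'R,3R,3'S)-2,2'-bis(4-bromophenyl)-7,7'-dihydroxy-[3,3'-bichromane]-4,4'-dione | O=C1c2ccc(O)cc2O[C@H](c2ccc(Br)cc2)[C@H]1[C@@H]1C(=O)c2ccc(O)cc2O[C@H]1c1ccc(Br)cc1
F7 | step 9 | meso-(2S,2'R,3R,3'S)-7,7'-dihydroxy-2,2'-bis[4-(4,4,5,5-tetramethyl-1,3,2-dioxaborolan-2-yl)phenyl]-[3,3'-bichromane]-4,4'-dione | O=C1c2ccc(O)cc2O[C@H](c2ccc(B3OC(C)(C)C(C)(C)O3)cc2)[C@H]1[C@@H]1C(=O)c2ccc(O)cc2O[C@H]1c1ccc(B2OC(C)(C)C(C)(C)O2)cc1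
A1 | alternative 1 | bis[4-methoxy-2-(methoxymethoxy)phenyl]acetylene | COCOc1cc(OC)ccc1C#Cc1ccc(OC)cc1OCOC
A2 | alternative 1 | maleic anhydride (also used in alternative 2) | O=C1OC(=O)C=C1
A3 | alternative 1 | cis-1,2-bis[4-methoxy-2-(methoxymethoxy)phenyl]cyclobut-1-ene-3,4-dicarboxylic anhydride | O=C1OC(=O)[C@H]2C(c3ccc(OC)cc3OCOC)=C(c3ccc(OC)cc3OCOC)[C@@H]12
A4 | alternative 2 | (1E,3E)-1,4-bis(4-methoxyphenyl)buta-1,3-diene | COc1ccc(/C=C/C=C/c2ccc(OC)cc2)cc1
A5 | alternative 2 | all-cis-3,6-bis(4-methoxyphenyl)cyclohex-4-ene-1,2-dicarboxylic anhydride (meso endo adduct) | O=C1OC(=O)[C@H]2[C@@H]1[C@@H](c1ccc(OC)cc1)C=C[C@H]2c1ccc(OC)cc1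
A6 | alternative 3 | 7,7'-dimethoxy-4H,4'H-[3,3'-bichromene]-4,4'-dione | COc1ccc2c(=O)c(-c3coc4cc(OC)ccc4c3=O)coc2c1
A7 | alternative 3 | 4-methoxyphenylmagnesium bromide | COc1ccc([Mg]Br)cc1
A8 | alternative 3 | meso-(2S,2'R,3R,3'S)-7,7'-dimethoxy-2,2'-bis(4-methoxyphenyl)-[3,3'-bichromane]-4,4'-dione | O=C1c2ccc(OC)cc2O[C@H](c2ccc(OC)cc2)[C@H]1[C@@H]1C(=O)c2ccc(OC)cc2O[C@H]1c1ccc(OC)cc1
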